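**Direct plan and its weak points**

A direct plan would buy all four rings and make the three diaryl ether bonds by SNAr of phenoxides on 4-fluoro-3,5-dimethoxybenzaldehyde (A1). 5-Methoxyresorcinol (A2) would be mono-arylated to aldehyde A3, a Dakin oxidation would give diol A4, a twofold SNAr with A1 dialdehyde A5, a twofold Dakin oxidation diol A6, and BBr3 the target.
Its weakest steps would be:
- the mono-arylation of the symmetric diol A2: only an excess of A2 would hold it at one ether, so bis-arylation and a separation are built in;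
- the ether formations, above all the twofold capping of A4: each C–O bond would be made at the fluorine-bearing carbon between two methoxy groups, shielded and deactivated by both donors, at 110–120 °C with carbonate and free aldehydes present;
- the Dakin oxidations A3 → A4 and A5 → A6: three Baeyer–Villiger events that build no bond and only remove the formyl activators, the first on a substrate whose free, electron-rich phenol ring is open to the peracid.

**Retrosynthetic overview of the new route**

Ring A (C1 and C3 carry the ether oxygens, C5 the hydroxyl, C2, C4 and C6 are CH) would not be bought but built last; its six carbons come from two molecules of dichloroacetylene (made once from trichloroethylene) and one of dichloroketene.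
Key disconnection: C2–C3 and C4–C5 of ring A, by Danheiser benzannulation of the ring B cyclobutenone 18 with the rings C–D ethynyl ether 10; the C5 hydroxyl appears free.
Each oxygen on C1 and C3 comes from a hindered phenol (1 or 4) that is first bound to a two-carbon sp unit, never to a shielded aryl carbon. The D–O–C ether is made at the unhindered carbon of ring C para to its phenol oxygen.
Rings B, C and D are bought and ring A closes last. No symmetric diol is desymmetrized, no activating group is carried and oxidized away, and the position of every new bond follows from the mechanism.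

Key step: step 10

Remark on the chemistry: the target has no stereocentre. Compounds 1, 2, 5 and 15 are taken as purchased. Dichloroacetylene 6 would be handled only as a dilute THF solution under argon, never concentrated, and divided between steps 4 and 6 on the day it is made. The terminal aryl ethynyl ethers 10 and 14 would be used soon after they are made.

**Route**

Step 1
Reactants: 1 2,4,6-trimethoxyphenol; 2 5-iodo-1,2,3-trimethoxybenzene
Product: 3 1,2,3-trimethoxy-5-(2,4,6-trimethoxyphenoxy)benzene
Conditions: 1 (1.2 equiv), CuI (10 mol %), picolinic acid (20 mol %), K3PO4 (2 equiv), DMSO, 90 °C, Ar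
Reagents that add atoms: none
Why: Ullmann-type copper-catalysed C–O coupling in which the hindered partner is the nucleophile and the aryl iodide has two free ortho positions, a pairing for which the picolinic acid system is suited; argon keeps the electron-rich phenoxide of 1 from being oxidized.

Step 2
Reactants: 3 1,2,3-trimethoxy-5-(2,4,6-trimethoxyphenoxy)benzene
Product: 4 2,6-dimethoxy-4-(2,4,6-trimethoxyphenoxy)phenol
Conditions: BCl3 (1.2 equiv), CH2Cl2, −20 → 0 °C; then H2O
Reagents that add atoms: none
Why: Lewis acid cleavage of an aryl methyl ether by BCl3, which is selective for a methoxy group flanked by two ortho substituents; only the central methoxy group of ring C qualifies (twisted out of the ring plane, most basic oxygen, chelate with a neighbouring methoxy group), while the five others have at most one ortho neighbour.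

Step 3
Reactants: 5 trichloroethylene
Product: 6 dichloroacetylene
Conditions: KH (1.1 equiv), MeOH (cat.), THF, 0 °C → rt, Ar; the clear THF solution is drawn off from the KCl, kept at 0 °C and used the same day
Reagents that add atoms: none
Why: Base-induced dehydrochlorination of trichloroethylene, in which the catalytic potassium methoxide is the kinetic base and KH regenerates it with loss of hydrogen, a known way to a stock solution of dichloroacetylene in THF; one batch serves both branches.

Step 4
Reactants: 4 2,6-dimethoxy-4-(2,4,6-trimethoxyphenoxy)phenol; 6 dichloroacetylene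
Product: 7 2-{[(E)-1,2-dichloroethenyl]oxy}-1,3-dimethoxy-5-(2,4,6-trimethoxyphenoxy)benzene
Conditions: 6 (1.5 equiv, THF solution), K2CO3 (1 equiv), DMF, 0 °C → rt, Ar
Reagents that add atoms: none
Why: Nucleophilic anti addition of the potassium phenoxide to dichloroacetylene and protonation of the resulting vinyl anion by further phenol (the bond-forming half of the dichlorovinyl ether synthesis), in which the hindered oxygen meets a linear two-carbon electrophile, so the two ortho methoxy groups do not slow it; anti addition gives the E isomer.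

Step 5
Reactants: 7 2-{[(E)-1,2-dichloroethenyl]oxy}-1,3-dimethoxy-5-(2,4,6-trimethoxyphenoxy)benzene
Product: 10 2-(ethynyloxy)-1,3-dimethoxy-5-(2,4,6-trimethoxyphenoxy)benzene, via chloroethynyl ether 8 (not isolated), via lithium acetylide 9 (not isolated)
Conditions: n-BuLi (2.3 equiv), THF, −78 → −40 °C; then H2O, −78 °C → rt
Reagents that add atoms: none
Why: Ynol ether synthesis from a dichlorovinyl ether: n-BuLi eliminates HCl to the chloroalkyne, chlorine–lithium exchange gives the lithium acetylide and water gives the terminal ethynyl ether; at −78 °C ring lithiation of the methoxyarenes is too slow to interfere.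

Step 6
Reactants: 1 2,4,6-trimethoxyphenol; 6 dichloroacetylene
Product: 11 2-{[(E)-1,2-dichloroethenyl]oxy}-1,3,5-trimethoxybenzene
Conditions: 6 (1.5 equiv, THF solution), K2CO3 (1 equiv), DMF, 0 °C → rt, Ar
Reagents that add atoms: none
Why: The same anti addition of a hindered phenoxide to dichloroacetylene as in step 4, here with a second portion of the solution of 6 and on the phenol that becomes ring B.

Step 7
Reactants: 11 2-{[(E)-1,2-dichloroethenyl]oxy}-1,3,5-trimethoxybenzene
Product: 14 2-(ethynyloxy)-1,3,5-trimethoxybenzene, via chloroethynyl ether 12 (not isolated), via lithium acetylide 13 (not isolated)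
Conditions: n-BuLi (2.3 equiv), THF, −78 → −40 °C; then H2O, −78 °C → rt
Reagents that add atoms: none
Why: The same elimination, chlorine–lithium exchange and protonation as in step 5.

Step 8
Reactants: 14 2-(ethynyloxy)-1,3,5-trimethoxybenzene; 15 trichloroacetyl chloride
Product: 17 4,4-dichloro-3-(2,4,6-trimethoxyphenoxy)cyclobut-2-en-1-one, via dichloroketene 16 (not isolated)
Conditions: 15 (1.5 equiv), Zn–Cu couple (2 equiv), Et2O–DME, 0 °C → rt
Reagents that add atoms: none
Why: [2+2] cycloaddition of dichloroketene, made in the flask by zinc dechlorination of 15, with the electron-rich alkyne, whose CH carbon bonds to the ketene carbonyl carbon so that only the 3-aryloxy regioisomer should form; DME binds the ZnCl2.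

Step 9
Reactants: 17 4,4-dichloro-3-(2,4,6-trimethoxyphenoxy)cyclobut-2-en-1-one
Product: 18 3-(2,4,6-trimethoxyphenoxy)cyclobut-2-en-1-one
Conditions: Zn dust (4 equiv), AcOH (4 equiv), TMEDA (4 equiv), THF, 0 °C → rt
Reagents that add atoms: none
Why: Reductive dechlorination of the α,α-dichloroketone by zinc in amine-buffered acetic acid, the usual way from dichloroketene adducts to cyclobutenones; the buffered, alcohol-free medium should spare the vinylogous aryl ester.

Step 10
Reactants: 18 3-(2,4,6-trimethoxyphenoxy)cyclobut-2-en-1-one; 10 2-(ethynyloxy)-1,3-dimethoxy-5-(2,4,6-trimethoxyphenoxy)benzene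
Product: 23 3-[2,6-dimethoxy-4-(2,4,6-trimethoxyphenoxy)phenoxy]-5-(2,4,6-trimethoxyphenoxy)phenol, via vinylketene 19 (not isolated), via vinylcyclobutenone 20 (not isolated), via dienylketene 21 (not isolated), via cyclohexadienone 22 (not isolated)
Conditions: 18 (1.3 equiv), toluene, 80 → 110 °C, Ar; then K2CO3 (cat.), MeOH, rt
Reagents that add atoms: none
Why: Heating opens cyclobutenone 18 by 4π electrocyclic ring opening to vinylketene 19, whose ketene C=C adds ynol ether 10 in a [2+2] cycloaddition to give vinylcyclobutenone 20; a second 4π opening gives dienylketene 21, 6π electrocyclization gives cyclohexadienone 22, and tautomerization gives phenol 23. The closest known reaction type is the Danheiser benzannulation of cyclobutenones with alkoxyacetylenes, which gives resorcinol monoethers with this oxygen pattern. Ring A is the only ring closed: C4–C5 and C2–C3 form in the [2+2] step and C5–C6 is re-formed in the 6π electrocyclization, a six-membered closure without strain that is driven by aromatization. No stereocentre remains, since the sp3 carbon of 20 is lost on ring opening. The step needs regioselectivity only: the polarized ynol ether bonds through its CH carbon to the ketene carbonyl carbon, so the two aryloxy groups must end up meta to each other and to the new hydroxyl (a [4+2] pathway would give the same isomer). Any O-acylation of 23 by ketene 19 would be undone by the catalytic methanolysis at the end.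

Step 11
Reactants: 23 3-[2,6-dimethoxy-4-(2,4,6-trimethoxyphenoxy)phenoxy]-5-(2,4,6-trimethoxyphenoxy)phenol
Product: 24 2-{3-[2,6-dihydroxy-4-(2,4,6-trihydroxyphenoxy)phenoxy]-5-hydroxyphenoxy}benzene-1,3,5-triol (CNP0159471.0)
Conditions: BBr3 (12 equiv), CH2Cl2, −78 °C → rt, Ar; then H2O, 0 °C
Reagents that add atoms: none
Why: Lewis acid cleavage of all eight aryl methyl ethers, in which bromide attacks only the methyl carbon of each boron-complexed ether, so the three diaryl ether bonds should stay intact; the nonaphenol should be handled under argon.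

**Compound list**

1 | 2,4,6-trimethoxyphenol | COc1cc(OC)c(O)c(OC)c1 | starting material
2 | 5-iodo-1,2,3-trimethoxybenzene | COc1cc(I)cc(OC)c1OC | starting material
3 | 1,2,3-trimethoxy-5-(2,4,6-trimethoxyphenoxy)benzene | COc1cc(OC)c(Oc2cc(OC)c(OC)c(OC)c2)c(OC)c1 | intermediate
4 | 2,6-dimethoxy-4-(2,4,6-trimethoxyphenoxy)phenol | COc1cc(OC)c(Oc2cc(OC)c(O)c(OC)c2)c(OC)c1 | intermediate
5 | trichloroethylene | ClC=C(Cl)Cl | starting material
6 | dichloroacetylene (kept as a dilute THF solution) | ClC#CCl | intermediate
7 | 2-{[(E)-1,2-dichloroethenyl]oxy}-1,3-dimethoxy-5-(2,4,6-trimethoxyphenoxy)benzene | Cl/C=C(/Cl)Oc1c(OC)cc(Oc2c(OC)cc(OC)cc2OC)cc1OC | intermediate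
8 | 2-[(chloroethynyl)oxy]-1,3-dimethoxy-5-(2,4,6-trimethoxyphenoxy)benzene (not isolated) | ClC#COc1c(OC)cc(Oc2c(OC)cc(OC)cc2OC)cc1OC | intermediate
9 | lithium acetylide of 10, lithium on the terminal alkyne carbon (not isolated) | [Li]C#COc1c(OC)cc(Oc2c(OC)cc(OC)cc2OC)cc1OC | intermediate
10 | 2-(ethynyloxy)-1,3-dimethoxy-5-(2,4,6-trimethoxyphenoxy)benzene | C#COc1c(OC)cc(Oc2c(OC)cc(OC)cc2OC)cc1OC | intermediate
11 | 2-{[(E)-1,2-dichloroethenyl]oxy}-1,3,5-trimethoxybenzene | Cl/C=C(/Cl)Oc1c(OC)cc(OC)cc1OC | intermediate
12 | 2-[(chloroethynyl)oxy]-1,3,5-trimethoxybenzene (not isolated) | ClC#COc1c(OC)cc(OC)cc1OC | intermediate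
13 | lithium acetylide of 14, lithium on the terminal alkyne carbon (not isolated) | [Li]C#COc1c(OC)cc(OC)cc1OC | intermediate
14 | 2-(ethynyloxy)-1,3,5-trimethoxybenzene | C#COc1c(OC)cc(OC)cc1OC | intermediate
15 | trichloroacetyl chloride | O=C(Cl)C(Cl)(Cl)Cl | starting material
16 | dichloroketene (not isolated) | O=C=C(Cl)Cl | intermediate
17 | 4,4-dichloro-3-(2,4,6-trimethoxyphenoxy)cyclobut-2-en-1-one | O=C1C=C(Oc2c(OC)cc(OC)cc2OC)C1(Cl)Cl | intermediate
18 | 3-(2,4,6-trimethoxyphenoxy)cyclobut-2-en-1-one | O=C1C=C(Oc2c(OC)cc(OC)cc2OC)C1 | intermediate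
19 | 3-(2,4,6-trimethoxyphenoxy)buta-1,3-dien-1-one (vinylketene, not isolated) | O=C=CC(=C)Oc1c(OC)cc(OC)cc1OC | intermediate
20 | 3-[2,6-dimethoxy-4-(2,4,6-trimethoxyphenoxy)phenoxy]-4-[1-(2,4,6-trimethoxyphenoxy)ethenyl]cyclobut-2-en-1-one (racemic, not isolated) | O=C1C=C(Oc2c(OC)cc(Oc3c(OC)cc(OC)cc3OC)cc2OC)C1C(=C)Oc4c(OC)cc(OC)cc4OC | intermediate
21 | (3E)-3-[2,6-dimethoxy-4-(2,4,6-trimethoxyphenoxy)phenoxy]-5-(2,4,6-trimethoxyphenoxy)hexa-1,3,5-trien-1-one (dienylketene, ketene carbon and vinyl group cis, not isolated) | O=C=C/C(Oc1c(OC)cc(Oc2c(OC)cc(OC)cc2OC)cc1OC)=C\C(=C)Oc3c(OC)cc(OC)cc3OC | intermediate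
22 | 3-[2,6-dimethoxy-4-(2,4,6-trimethoxyphenoxy)phenoxy]-5-(2,4,6-trimethoxyphenoxy)cyclohexa-2,4-dien-1-one (not isolated) | O=C1C=C(Oc2c(OC)cc(Oc3c(OC)cc(OC)cc3OC)cc2OC)C=C(Oc4c(OC)cc(OC)cc4OC)C1 | intermediate
23 | 3-[2,6-dimethoxy-4-(2,4,6-trimethoxyphenoxy)phenoxy]-5-(2,4,6-trimethoxyphenoxy)phenol | Oc1cc(Oc2c(OC)cc(OC)cc2OC)cc(Oc2c(OC)cc(Oc3c(OC)cc(OC)cc3OC)cc2OC)c1 | intermediate
24 | 2-{3-[2,6-dihydroxy-4-(2,4,6-trihydroxyphenoxy)phenoxy]-5-hydroxyphenoxy}benzene-1,3,5-triol | Oc1cc(Oc2c(O)cc(O)cc2O)cc(Oc2c(O)cc(Oc3c(O)cc(O)cc3O)cc2O)c1 | target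

**Step count and risks**

Total step count: 11. Longest linear sequence: 7 steps (steps 3, 6, 7, 8, 9, 10, 11, from trichloroethylene through the ring B branch; the rings C–D branch through steps 1, 2, 4, 5, 10, 11 has 6).

The three steps most likely to fail:

1. Step 10 (benzannulation). The vinylketene from 18 may oligomerize or acylate instead of adding the aryl ynol ether, which is less nucleophilic than an alkyl ynol ether, or the ynol ether may decompose at 80–110 °C before it is trapped. Fallback: ring A would be bought instead of built. Setting out from 1, a chemoselective Ullmann coupling (CuI, picolinic acid, K3PO4, DMSO, 80 °C) with 1-bromo-3-iodo-5-methoxybenzene F1 at the C–I bond would give 2-(3-bromo-5-methoxyphenoxy)-1,3,5-trimethoxybenzene F2. A second Ullmann coupling of F2 with phenol 4 at 110 °C would give the nonamethyl ether 2-[3-methoxy-5-(2,4,6-trimethoxyphenoxy)phenoxy]-1,3-dimethoxy-5-(2,4,6-trimethoxyphenoxy)benzene F3. BBr3 under the conditions of step 11 would then cleave all nine methyl ethers, and the route is rejoined at 24.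

2. Step 2 (selective demethylation). The Lewis acid may fail to single out the central methoxy group, with cleavage of a methoxy group next to the diaryl ether oxygen on ring D or incomplete conversion. Fallback: the phenol oxygen would be marked from the start by an orthogonal group. Setting out from 1, 4-bromo-2,6-dimethoxyphenol F4 would be benzylated (benzyl bromide, K2CO3, DMF) to 2-(benzyloxy)-5-bromo-1,3-dimethoxybenzene F5. Ullmann coupling of F5 with 1 (CuI, picolinic acid, K3PO4, DMSO, 110 °C) would give 2-(benzyloxy)-1,3-dimethoxy-5-(2,4,6-trimethoxyphenoxy)benzene F6, and hydrogenolysis (H2, Pd/C, EtOAc) would give 4, where the route is rejoined.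

3. Step 9 (dechlorination). The vinylogous aryl ester may lose its aryloxy group by addition–elimination, or the four-membered ring may open or be over-reduced under the zinc and acid conditions. Fallback: the chlorine atoms would never be introduced. Setting out from 14, a [2+2] cycloaddition with ketene F7 (gas from the pyrolysis of acetone, passed into CH2Cl2 at 0 °C), the reaction by which 3-ethoxycyclobut-2-en-1-one is made from ethoxyacetylene, would give 18 directly, where the route is rejoined.

**Further compounds**

F1 | step 10 | 1-bromo-3-iodo-5-methoxybenzene (purchased) | COc1cc(Br)cc(I)c1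
F2 | step 10 | 2-(3-bromo-5-methoxyphenoxy)-1,3,5-trimethoxybenzene | COc1cc(Br)cc(Oc2c(OC)cc(OC)cc2OC)c1
F3 | step 10 | 2-[3-methoxy-5-(2,4,6-trimethoxyphenoxy)phenoxy]-1,3-dimethoxy-5-(2,4,6-trimethoxyphenoxy)benzene | COc1cc(Oc2c(OC)cc(OC)cc2OC)cc(Oc2c(OC)cc(Oc3c(OC)cc(OC)cc3OC)cc2OC)c1
F4 | step 2 | 4-bromo-2,6-dimethoxyphenol (purchased) | COc1cc(Br)cc(OC)c1O
F5 | step 2 | 2-(benzyloxy)-5-bromo-1,3-dimethoxybenzene | COc1cc(Br)cc(OC)c1OCc1ccccc1
F6 | step 2 | 2-(benzyloxy)-1,3-dimethoxy-5-(2,4,6-trimethoxyphenoxy)benzene | COc1cc(OC)c(Oc2cc(OC)c(OCc3ccccc3)c(OC)c2)c(OC)c1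
F7 | step 9 | ketene (gas, from pyrolysis of acetone) | C=C=O
A1 | direct plan | 4-fluoro-3,5-dimethoxybenzaldehyde | COc1cc(C=O)cc(OC)c1F
A2 | direct plan | 5-methoxyresorcinol | COc1cc(O)cc(O)c1
A3 | direct plan | 4-(3-hydroxy-5-methoxyphenoxy)-3,5-dimethoxybenzaldehyde | COc1cc(O)cc(Oc2c(OC)cc(C=O)cc2OC)c1
A4 | direct plan | 3-(4-hydroxy-2,6-dimethoxyphenoxy)-5-methoxyphenol | COc1cc(O)cc(Oc2c(OC)cc(O)cc2OC)c1
A5 | direct plan | 4-{3-[4-(4-formyl-2,6-dimethoxyphenoxy)-2,6-dimethoxyphenoxy]-5-methoxyphenoxy}-3,5-dimethoxybenzaldehyde | COc1cc(Oc2c(OC)cc(C=O)cc2OC)cc(Oc2c(OC)cc(Oc3c(OC)cc(C=O)cc3OC)cc2OC)c1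
A6 | direct plan | 4-{3-[4-(4-hydroxy-2,6-dimethoxyphenoxy)-2,6-dimethoxyphenoxy]-5-methoxyphenoxy}-3,5-dimethoxyphenol | COc1cc(Oc2c(OC)cc(O)cc2OC)cc(Oc2c(OC)cc(Oc3c(OC)cc(O)cc3OC)cc2OC)c1
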